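A flat stretch of target in the dusk flask cannot tell by itself whether target has stopped at a one-way split or at a balance, and the choice among the options hangs on which it is.

| flask | solid substrate | temperature | remark | time |
|---|---|---|---|---|
| dusk | 1 mM | 70 °C | the very flask that is asked about, followed so far |  |
| dawn | 1 mM | 55 °C | run made earlier |  |
| flask | 1.0 mM | 70 °C |  | 2.0 min |

dusk run (percent of the solid substrate charged)

| time / s | target / % | solid substrate / % |
|---|---|---|
| 10.0 | 7.7 | 68.7 |
| 12.0 | 9.8 | 63.7 |
| 20.0 | 20.2 | 44.2 |
| 30.0 | 33.1 | 21.5 |
| 50.0 | 52.4 | 0.3 |
| 80.0 | 54.4 | 0 |

dawn run (percent of the solid substrate charged)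

| time / min | target / % | solid substrate / % |
|---|---|---|
| 0.333 | 8.2 | 48.6 |
| 0.417 | 11.4 | 40.3 |
| 0.667 | 21.5 | 19.5 |
| 1.00 | 36.1 | 0.4 |
| 2.00 | 54.8 | 0 |
| 3.00 | 56.8 | 0 |

(scatter of a reading: 0.3 percentage points)

- as a solid, counted per litre of solution: solid substrate
- target taken out counts as made
- the earlier runs were read with a standard deviation of 0.3 percentage points
- steps thought possible: starting material <-> target; target <-> isomer of the product A; isomer of the product A <-> isomer of the product B; solid substrate <-> starting material
- at the start none of the solid substrate is in solution

- alder: at 2.0 min take out 90 % of the target then present, then wait 2.0 min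
- cedar: at 2.0 min raise the temperature by 25 K, then wait 2.0 min
- oak: change nothing and wait 2.0 min more

- target, in percent of the solid substrate first charged, at 2.0 min
- which option adds most target ("none" when 2 percentage points or less is all one gets) (alder / cedar / oak / none)
- target present, with what was taken out counted in, in percent of the solid substrate first charged, after cedar
- target present, with what was taken out counted in, in percent of the solid substrate first charged, after oak

Two chemists read these runs and start from the same number. The last dusk reading has 54.4 % of target with solid at 0 %, which gives 1.19 for target over the remainder of the charge, called here the standing ratio, one rate divided by another so that time drops out.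

The first chemist, the splitter, reads it as a selectivity factor: dissolved material forks one way, the rate into target against the rate into the remainder, and what has gone to the remainder stays there, so taking target out of the dusk flask brings no more and heat after the fork changes nothing.

The second chemist, the balancer, whose reckoning I make my own, reads it as the rate of forming target, per unit of the remainder, against the rate of its going back, per unit of target, so that the dusk flask rebuilds the same ratio after a disturbance. The wait of 2.0 min is longer than the 30.0 s in which the dusk run went from 52.4 % to 54.4 %, so I expect the balance to return within it. Taking out 90 % of the target leaves a smaller pool that divides again by the same ratio, and with target taken out counted in, that gains 22 percentage points. The dawn run, cooler, stood higher at 1.31, so the balancer expects cedar to lose target, by an amount I put no figure on. Both chemists expect the dusk flask to hold about 54.4 % at 2.0 min and oak to stay under the mark of 2 points.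

The forecast, on the balancer's side, gave 54.6 %, alder as the best option, 51.2 % after cedar and 54.7 % after oak, holding that “this looks like a reversible equilibrium”.

The dusk flask gave 53.9 %, and alder added 22 points against my 22 points, while oak brought −0.098 points and cedar left 38.5 %.

    starting material ⇌ target (K = 24.0, k = 0.0620 s⁻¹, Ea = 83.0 kJ mol⁻¹, ΔH = 9.00 kJ mol⁻¹)
    target ⇌ isomer of the product A (K = 0.430, k = 0.0410 s⁻¹, Ea = 82.0 kJ mol⁻¹, ΔH = 48.0 kJ mol⁻¹)
    isomer of the product A ⇌ isomer of the product B (K = 0.900, k = 0.500 s⁻¹, Ea = 74.0 kJ mol⁻¹, ΔH = −73.0 kJ mol⁻¹)
    solid substrate ⇌ starting material, rate k4*(cs4 - [starting material]) while solid is left; crystals form when [starting material] > cs4 (solubility = 0.840 mM, k = 0.0440 s⁻¹)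
    (constants at 70 °C)

The splitter's one-way picture has its region early in the dusk flask, where at 0.200 min isomer of the product A held 0.914 %, less than the 9.67 % of target. After cedar the standing ratio of the dusk flask came to 0.626, and the neighbour flask kept at 95 °C, holding 38.5 % of target at 2.00 min, stood at 0.626.

All runs stem from a simulated flask for substances that don't exist.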